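## Retrosynthetic overview

- Target 24 ⇒ intramolecular indium Barbier allylation (C1–C2) of the ω-formyl (Z)-2-(bromomethyl)enoate 21, then lactonisation. This closes the 14-membered carbocycle and the cis-fused α-methylene-γ-lactone last.
- 21 ⇒ cross-metathesis (C1=C15), acetylation, Weinreb amide → enal, and Z-selective Wittig (C12=C13) on the α-peroxy methyl ketone 14.
- 14 ⇒ the 1,2-dioxane, formed first by singlet-oxygen [4+2] cycloaddition onto the (E,E)-dienol 11 and diimide reduction; the C7 carbinol directs C8 and C11.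
- 11 ⇒ HWE (C3=C4), MeLi opening of the lactone, Heck coupling (C9–C10), carboalumination–iodination and alkyne homologation of lactone 1.
- Ring order: 1,2-dioxane (step 7) → 14-membered carbocycle (step 14) → γ-lactone (step 14). The only bought stereocentre is C7, from lactone 1 (made from L-glutamic acid).

Assumption: the target is taken exactly as drawn, i.e. (1S,2S,3E,7S,8S,11R,12Z) in cembrane numbering with a cis-fused lactone, and compounds 1, 6, 9, 15 and 20 are taken as commercial.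

## Route

Step 1
Reactants: 1 (5S)-5-(hydroxymethyl)dihydrofuran-2(3H)-one
Product: 2 (2S)-5-oxotetrahydrofuran-2-carbaldehyde
Conditions: TEMPO (cat.), PhI(OAc)2, CH2Cl2, rt; used crude
Reagents that add atoms: none
Why: Oxoammonium (TEMPO) oxidation of the primary alcohol stops at the aldehyde under anhydrous, near-neutral conditions, so the bought stereocentre (future C7, S) is not epimerised.

Step 2
Reactants: 2 (2S)-5-oxotetrahydrofuran-2-carbaldehyde
Product: 3 (5S)-5-ethynyldihydrofuran-2(3H)-one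
Conditions: (MeO)2P(O)CHN2, KOtBu, THF, −78 °C to rt
Reagents that add atoms: dimethyl (diazomethyl)phosphonate, COP(=O)(OC)C=[N+]=[N-]
Why: Seyferth–Gilbert homologation (HWE-type addition, loss of N2, 1,2-H shift of the alkylidene carbene) turns CHO into C≡CH at low temperature without opening the lactone or touching the stereocentre.

Step 3
Reactants: 3 (5S)-5-ethynyldihydrofuran-2(3H)-one
Product: 5 (5S)-5-[(1E)-1-iodoprop-1-en-2-yl]dihydrofuran-2(3H)-one, via alkenyldimethylalane 4 (not isolated)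
Conditions: AlMe3 (3 equiv), Cp2ZrCl2 (20 mol %), H2O (1.5 equiv), CH2Cl2, −20 °C; then I2, THF, −20 °C
Reagents that add atoms: trimethylaluminium, C[Al](C)C; iodine, II
Why: Negishi zirconium-catalysed carboalumination adds Me and Al syn with Me on the substituted carbon, and iodinolysis with retention gives only the (E)-iodide (C7 trans to I), which fixes the C8=C9 geometry.

Step 4
Reactants: 5 (5S)-5-[(1E)-1-iodoprop-1-en-2-yl]dihydrofuran-2(3H)-one; 6 2-methyl-2-vinyl-1,3-dioxolane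
Product: 7 (5S)-5-[(2E,4E)-5-(2-methyl-1,3-dioxolan-2-yl)penta-2,4-dien-2-yl]dihydrofuran-2(3H)-one
Conditions: Pd(OAc)2 (5 mol %), Ag2CO3, DMF, 50 °C
Reagents that add atoms: none
Why: Heck reaction under Jeffery-type conditions, in which carbopalladation at the terminal carbon of 6 and syn β-hydride elimination (impossible toward the quaternary ketal carbon) give the (E,E)-diene with retention of the iodide geometry.

Step 5
Reactants: 7 (5S)-5-[(2E,4E)-5-(2-methyl-1,3-dioxolan-2-yl)penta-2,4-dien-2-yl]dihydrofuran-2(3H)-one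
Product: 8 (5S,6E,8E)-5-hydroxy-6-methyl-9-(2-methyl-1,3-dioxolan-2-yl)nona-6,8-dien-2-one
Conditions: MeLi (1.05 equiv), THF, −78 °C; aq. NH4Cl
Reagents that add atoms: methyllithium, [Li]C
Why: Single addition of MeLi to the γ-lactone (the tetrahedral lithium hemiketal is stable at −78 °C) gives the C4 methyl ketone and frees the C7 hydroxyl needed as directing group.

Step 6
Reactants: 8 (5S,6E,8E)-5-hydroxy-6-methyl-9-(2-methyl-1,3-dioxolan-2-yl)nona-6,8-dien-2-one; 9 diethyl {2-[methoxy(methyl)amino]-2-oxoethyl}phosphonate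
Product: 11 (2E,6S,7E,9E)-6-hydroxy-N-methoxy-N,3,7-trimethyl-10-(2-methyl-1,3-dioxolan-2-yl)deca-2,7,9-trienamide, via sodium phosphonate carbanion 10 (not isolated)
Conditions: NaH (2.5 equiv), THF, 0 to 45 °C
Reagents that add atoms: none
Why: Horner–Wadsworth–Emmons olefination of the methyl ketone gives mainly the (E)-enamide (about 5:1, Z isomer removed by chromatography), and this acceptor-substituted alkene is inert to singlet oxygen in the next step.

Step 7
Reactants: 11 (2E,6S,7E,9E)-6-hydroxy-N-methoxy-N,3,7-trimethyl-10-(2-methyl-1,3-dioxolan-2-yl)deca-2,7,9-trienamide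
Product: 12 (2E,6S)-6-hydroxy-N-methoxy-N,3-dimethyl-6-[(3S,6R)-3-methyl-6-(2-methyl-1,3-dioxolan-2-yl)-3,6-dihydro-1,2-dioxin-3-yl]hex-2-enamide
Conditions: O2, TPP (cat.), hν (visible), CCl4, 0 °C
Reagents that add atoms: dioxygen, O=O
Why: Singlet-oxygen [4+2] cycloaddition (hetero-Diels–Alder) adds suprafacially to the (E,E)-diene, so the bonds to C7 and C12 end up cis on the new ring, and hydrogen bonding of the free (7S)-hydroxyl in the non-polar solvent steers O2 to the like face to give (8S,11R) (expected dr about 3–4:1).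

Step 8
Reactants: 12 (2E,6S)-6-hydroxy-N-methoxy-N,3-dimethyl-6-[(3S,6R)-3-methyl-6-(2-methyl-1,3-dioxolan-2-yl)-3,6-dihydro-1,2-dioxin-3-yl]hex-2-enamide
Product: 13 (2E,6S)-6-hydroxy-N-methoxy-N,3-dimethyl-6-[(3S,6R)-3-methyl-6-(2-methyl-1,3-dioxolan-2-yl)-1,2-dioxan-3-yl]hex-2-enamide
Conditions: KO2CN=NCO2K, AcOH, CH2Cl2, 0 °C; minor diastereomer removed by chromatography
Reagents that add atoms: none
Why: Diimide reduction transfers H2 syn to the cis-disubstituted ring alkene without cleaving the O–O bond and leaves the trisubstituted conjugated alkene alone, while the acidic medium avoids Kornblum–DeLaMare opening of the dioxene.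

Step 9
Reactants: 13 (2E,6S)-6-hydroxy-N-methoxy-N,3-dimethyl-6-[(3S,6R)-3-methyl-6-(2-methyl-1,3-dioxolan-2-yl)-1,2-dioxan-3-yl]hex-2-enamide
Product: 14 (2E,6S)-6-[(3S,6R)-6-acetyl-3-methyl-1,2-dioxan-3-yl]-6-hydroxy-N-methoxy-N,3-dimethylhex-2-enamide
Conditions: PPTS, acetone–H2O, 40 °C
Reagents that add atoms: water, O
Why: Mild acid-catalysed ketal hydrolysis unmasks the C12 methyl ketone, and the saturated dialkyl peroxide and all stereocentres are stable to weak acid.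

Step 10
Reactants: 14 (2E,6S)-6-[(3S,6R)-6-acetyl-3-methyl-1,2-dioxan-3-yl]-6-hydroxy-N-methoxy-N,3-dimethylhex-2-enamide; 15 (but-3-en-1-yl)triphenylphosphonium bromide
Product: 17 (2E,6S)-6-{(3S,6R)-6-[(2Z)-hexa-2,5-dien-2-yl]-3-methyl-1,2-dioxan-3-yl}-6-hydroxy-N-methoxy-N,3-dimethylhex-2-enamide, via phosphorus ylide 16 (not isolated)
Conditions: 15 (3 equiv), NaN(SiMe3)2, THF, −78 °C; then 14, −78 to 0 °C
Reagents that add atoms: none
Why: Wittig olefination of an α-oxygenated methyl ketone with a salt-free non-stabilised ylide gives the Z-trisubstituted alkene (C11 cis to C14), and fast carbonyl addition at −78 °C outruns deprotonation of the hindered C11–H that would trigger Kornblum–DeLaMare cleavage.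

Step 11
Reactants: 17 (2E,6S)-6-{(3S,6R)-6-[(2Z)-hexa-2,5-dien-2-yl]-3-methyl-1,2-dioxan-3-yl}-6-hydroxy-N-methoxy-N,3-dimethylhex-2-enamide
Product: 18 (2E,6S)-6-{(3S,6R)-6-[(2Z)-hexa-2,5-dien-2-yl]-3-methyl-1,2-dioxan-3-yl}-6-hydroxy-3-methylhex-2-enal
Conditions: iBu2AlH (2.5 equiv), CH2Cl2, −78 °C; aq. KNaC4H4O6
Reagents that add atoms: none
Why: Hydride reduction of the Weinreb amide stops at the chelated aluminium hemiaminal and gives the (E)-enal on work-up, and the 1,2-dioxane tolerates iBu2AlH at −78 °C.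

Step 12
Reactants: 18 (2E,6S)-6-{(3S,6R)-6-[(2Z)-hexa-2,5-dien-2-yl]-3-methyl-1,2-dioxan-3-yl}-6-hydroxy-3-methylhex-2-enal
Product: 19 (1S,4E)-1-{(3S,6R)-6-[(2Z)-hexa-2,5-dien-2-yl]-3-methyl-1,2-dioxan-3-yl}-4-methyl-6-oxohex-4-en-1-yl acetate
Conditions: Ac2O, pyridine, DMAP (cat.), CH2Cl2, 0 °C to rt
Reagents that add atoms: acetic anhydride, CC(=O)OC(C)=O
Why: DMAP-catalysed acylation of the only hydroxyl (hindered C7–OH) installs the acetate of the target with retention at C7.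

Step 13
Reactants: 19 (1S,4E)-1-{(3S,6R)-6-[(2Z)-hexa-2,5-dien-2-yl]-3-methyl-1,2-dioxan-3-yl}-4-methyl-6-oxohex-4-en-1-yl acetate; 20 methyl 2-(bromomethyl)acrylate
Product: 21 methyl (2Z,5Z)-6-{(3R,6S)-6-[(1S,4E)-1-acetoxy-4-methyl-6-oxohex-4-en-1-yl]-6-methyl-1,2-dioxan-3-yl}-2-(bromomethyl)hepta-2,5-dienoate
Conditions: second-generation Hoveyda–Grubbs catalyst (10 mol %), 20 (10 equiv), CH2Cl2, 40 °C
Reagents that add atoms: none
Why: Olefin cross-metathesis joins the only terminal alkene with the 1,1-disubstituted acrylate (the trisubstituted alkenes are spectators and dialkyl peroxides tolerate the ruthenium carbene) to give the isomer with the chain trans to CO2Me.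

Step 14
Reactants: 21 methyl (2Z,5Z)-6-{(3R,6S)-6-[(1S,4E)-1-acetoxy-4-methyl-6-oxohex-4-en-1-yl]-6-methyl-1,2-dioxan-3-yl}-2-(bromomethyl)hepta-2,5-dienoate
Product: 24 (1S,2S,3E,7S,8S,11R,12Z)-7-acetoxy-8,11-epidioxycembra-3,12,15(17)-trien-16,2-olide (target), via allylindium dibromide 22 (not isolated), via macrocyclic hydroxy ester 23 (not isolated)
Conditions: indium powder (In), THF–H2O 3:1, 0.002 M, rt; then PPTS (cat.), CH2Cl2, rt
Reagents that add atoms: none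
Why: Intramolecular Barbier allylation, in which the allylindium adds through its γ-carbon (C1) to the enal carbonyl (C2) via a chair transition state that makes the (Z)-reagent give the syn adduct (hence the cis-lactone after lactonisation), with the face fixed by the bridged dioxane and the C7 acetate in the folded 14-membered transition state.

## Compound list

1 | (5S)-5-(hydroxymethyl)dihydrofuran-2(3H)-one | O=C1CC[C@H](O1)CO | starting material
2 | (2S)-5-oxotetrahydrofuran-2-carbaldehyde | O=C1CC[C@H](O1)C=O | intermediate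
3 | (5S)-5-ethynyldihydrofuran-2(3H)-one | O=C1CC[C@H](O1)C#C | intermediate
4 | dimethyl{(1E)-2-[(2S)-5-oxotetrahydrofuran-2-yl]prop-1-en-1-yl}alane | O=C1CC[C@H](O1)/C(C)=C/[Al](C)C | intermediate
5 | (5S)-5-[(1E)-1-iodoprop-1-en-2-yl]dihydrofuran-2(3H)-one | O=C1CC[C@H](O1)/C(C)=C/I | intermediate
6 | 2-methyl-2-vinyl-1,3-dioxolane | C=CC1(C)OCCO1 | starting material
7 | (5S)-5-[(2E,4E)-5-(2-methyl-1,3-dioxolan-2-yl)penta-2,4-dien-2-yl]dihydrofuran-2(3H)-one | O=C1CC[C@H](O1)/C(C)=C/C=C/C2(C)OCCO2 | intermediate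
8 | (5S,6E,8E)-5-hydroxy-6-methyl-9-(2-methyl-1,3-dioxolan-2-yl)nona-6,8-dien-2-one | CC(=O)CC[C@H](O)/C(C)=C/C=C/C1(C)OCCO1 | intermediate
9 | diethyl {2-[methoxy(methyl)amino]-2-oxoethyl}phosphonate | CCOP(=O)(CC(=O)N(C)OC)OCC | starting material
10 | sodium salt of the carbanion of 9 | [Na+].CCOP(=O)(OCC)[CH-]C(=O)N(C)OC | intermediate
11 | (2E,6S,7E,9E)-6-hydroxy-N-methoxy-N,3,7-trimethyl-10-(2-methyl-1,3-dioxolan-2-yl)deca-2,7,9-trienamide | CON(C)C(=O)/C=C(\C)CC[C@H](O)/C(C)=C/C=C/C1(C)OCCO1 | intermediate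
12 | (2E,6S)-6-hydroxy-N-methoxy-N,3-dimethyl-6-[(3S,6R)-3-methyl-6-(2-methyl-1,3-dioxolan-2-yl)-3,6-dihydro-1,2-dioxin-3-yl]hex-2-enamide | CON(C)C(=O)/C=C(\C)CC[C@H](O)[C@]1(C)C=C[C@@H](OO1)C2(C)OCCO2 | intermediate
13 | (2E,6S)-6-hydroxy-N-methoxy-N,3-dimethyl-6-[(3S,6R)-3-methyl-6-(2-methyl-1,3-dioxolan-2-yl)-1,2-dioxan-3-yl]hex-2-enamide | CON(C)C(=O)/C=C(\C)CC[C@H](O)[C@]1(C)CC[C@@H](OO1)C2(C)OCCO2 | intermediate
14 | (2E,6S)-6-[(3S,6R)-6-acetyl-3-methyl-1,2-dioxan-3-yl]-6-hydroxy-N-methoxy-N,3-dimethylhex-2-enamide | CON(C)C(=O)/C=C(\C)CC[C@H](O)[C@]1(C)CC[C@@H](OO1)C(C)=O | intermediate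
15 | (but-3-en-1-yl)triphenylphosphonium bromide | [Br-].C=CCC[P+](c1ccccc1)(c1ccccc1)c1ccccc1 | starting material
16 | (but-3-en-1-ylidene)triphenylphosphorane | C=CCC=P(c1ccccc1)(c1ccccc1)c1ccccc1 | intermediate
17 | (2E,6S)-6-{(3S,6R)-6-[(2Z)-hexa-2,5-dien-2-yl]-3-methyl-1,2-dioxan-3-yl}-6-hydroxy-N-methoxy-N,3-dimethylhex-2-enamide | CON(C)C(=O)/C=C(\C)CC[C@H](O)[C@]1(C)CC[C@@H](OO1)/C(C)=C\CC=C | intermediate
18 | (2E,6S)-6-{(3S,6R)-6-[(2Z)-hexa-2,5-dien-2-yl]-3-methyl-1,2-dioxan-3-yl}-6-hydroxy-3-methylhex-2-enal | O=C/C=C(\C)CC[C@H](O)[C@]1(C)CC[C@@H](OO1)/C(C)=C\CC=C | intermediate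
19 | (1S,4E)-1-{(3S,6R)-6-[(2Z)-hexa-2,5-dien-2-yl]-3-methyl-1,2-dioxan-3-yl}-4-methyl-6-oxohex-4-en-1-yl acetate | O=C/C=C(\C)CC[C@H](OC(C)=O)[C@]1(C)CC[C@@H](OO1)/C(C)=C\CC=C | intermediate
20 | methyl 2-(bromomethyl)acrylate | C=C(CBr)C(=O)OC | starting material
21 | methyl (2Z,5Z)-6-{(3R,6S)-6-[(1S,4E)-1-acetoxy-4-methyl-6-oxohex-4-en-1-yl]-6-methyl-1,2-dioxan-3-yl}-2-(bromomethyl)hepta-2,5-dienoate | O=C/C=C(\C)CC[C@H](OC(C)=O)[C@]1(C)CC[C@@H](OO1)/C(C)=C\C/C=C(/C(=O)OC)CBr | intermediate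
22 | allylindium dibromide from 21 (CH2Br replaced by CH2InBr2) | O=C/C=C(\C)CC[C@H](OC(C)=O)[C@]1(C)CC[C@@H](OO1)/C(C)=C\C/C=C(/C(=O)OC)C[In](Br)Br | intermediate
23 | methyl 2-[(1S,2S,3E,7S,8S,11R,12Z)-7-acetoxy-2-hydroxy-4,8,12-trimethyl-8,11-epidioxycyclotetradeca-3,12-dien-1-yl]acrylate | COC(=O)C(=C)[C@H]1[C@@H](O)/C=C(\C)CC[C@H](OC(C)=O)[C@]2(C)CC[C@@H](OO2)/C(C)=C\C1 | intermediate
24 | (1S,2S,3E,7S,8S,11R,12Z)-7-acetoxy-8,11-epidioxycembra-3,12,15(17)-trien-16,2-olide: cis-fused α-methylene-γ-lactone on a 14-membered ring bridged by a 1,2-dioxane | C=C1C(=O)O[C@H]2/C=C(\C)CC[C@H](OC(C)=O)[C@]3(C)CC[C@@H](OO3)/C(C)=C\C[C@@H]12 | target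

## Step count and risk

Total step count: 14. Longest linear sequence: 14 steps (1 → 24); 6, 9, 15 and 20 are bought.

The three steps most likely to fail:

**Step 7 (cycloaddition).** The diene terminus C8 carries a methyl group cis to the diene, so ene reaction at C8=C9 can compete with the [4+2] mode. The hydroxyl-directed facial selectivity is only moderate because the carbinol has 1,2- but no 1,3-allylic strain. The fallback sets out from 11 and comes back at 14. The ketal is hydrolysed first (PPTS, wet acetone, 0 °C) to the hydroxy dienone (2E,6S,7E,9E)-6-hydroxy-N-methoxy-N,3,7-trimethyl-11-oxododeca-2,7,9-trienamide F1. This acceptor-substituted, sorbyl-ketone-type diene is much less prone to ene reaction and is photo-oxygenated (O2, TPP, hν, CH2Cl2, −30 °C) to the acetyl dioxene (2E,6S)-6-[(3S,6R)-6-acetyl-3-methyl-3,6-dihydro-1,2-dioxin-3-yl]-6-hydroxy-N-methoxy-N,3-dimethylhex-2-enamide F2. F2 is reduced at once with diimide (KO2CN=NCO2K, AcOH) to 14.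

**Step 13 (cross-metathesis).** Coupling a hindered 1,1-disubstituted bromomethyl acrylate to a polyfunctional peroxide may stall or cause alkene migration. The fallback sets out from 14 and comes back at 21, building the same unit by carbonyl chemistry:
- Wittig reaction of 14 with the ylide from [2-(1,3-dioxolan-2-yl)ethyl]triphenylphosphonium bromide (NaN(SiMe3)2, THF, −78 °C) gives the (Z)-alkene acetal (2E,6S)-6-{(3S,6R)-6-[(2Z)-4-(1,3-dioxolan-2-yl)but-2-en-2-yl]-3-methyl-1,2-dioxan-3-yl}-6-hydroxy-N-methoxy-N,3-dimethylhex-2-enamide F3.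
- iBu2AlH (−78 °C) gives the enal (2E,6S)-6-{(3S,6R)-6-[(2Z)-4-(1,3-dioxolan-2-yl)but-2-en-2-yl]-3-methyl-1,2-dioxan-3-yl}-6-hydroxy-3-methylhex-2-enal F4.
- Ac2O/pyridine/DMAP gives the acetate (1S,4E)-1-{(3S,6R)-6-[(2Z)-4-(1,3-dioxolan-2-yl)but-2-en-2-yl]-3-methyl-1,2-dioxan-3-yl}-4-methyl-6-oxohex-4-en-1-yl acetate F5.
- TsOH·H2O in wet acetone frees the aldehyde (1S,4E)-4-methyl-1-{(3S,6R)-3-methyl-6-[(2Z)-5-oxopent-2-en-2-yl]-1,2-dioxan-3-yl}-6-oxohex-4-en-1-yl acetate F6.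
- DABCO-catalysed Morita–Baylis–Hillman reaction with methyl acrylate (the β,β-disubstituted enal does not react) gives the allylic alcohol methyl (5Z)-6-{(3R,6S)-6-[(1S,4E)-1-acetoxy-4-methyl-6-oxohex-4-en-1-yl]-6-methyl-1,2-dioxan-3-yl}-3-hydroxy-2-methylidenehept-5-enoate F7.
- NBS/Me2S converts F7 with allylic transposition into 21.

**Step 14 (macrocyclisation).** Risks are oligomerisation, reduction of the O–O bond at the metal surface, and the unproven facial sense at C1/C2. The fallback sets out from 19 and comes back at 23, replacing the reductive metal by boron. Cross-metathesis of 19 with methyl 2-[(4,4,5,5-tetramethyl-1,3,2-dioxaborolan-2-yl)methyl]acrylate (second-generation Hoveyda–Grubbs catalyst) gives the allylboronate methyl (2E,5Z)-6-{(3R,6S)-6-[(1S,4E)-1-acetoxy-4-methyl-6-oxohex-4-en-1-yl]-6-methyl-1,2-dioxan-3-yl}-2-[(4,4,5,5-tetramethyl-1,3,2-dioxaborolan-2-yl)methyl]hepta-2,5-dienoate F8. Under high dilution (toluene, 60 °C, or Sc(OTf)3 cat. at rt) F8 undergoes intramolecular allylboration of the enal through a closed chair transition state. Hydrolysis of the borate gives 23, which lactonises to 24 as in step 14.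

## Further compounds

F1 | step 7 | (2E,6S,7E,9E)-6-hydroxy-N-methoxy-N,3,7-trimethyl-11-oxododeca-2,7,9-trienamide | CON(C)C(=O)/C=C(\C)CC[C@H](O)/C(C)=C/C=C/C(C)=O
F2 | step 7 | (2E,6S)-6-[(3S,6R)-6-acetyl-3-methyl-3,6-dihydro-1,2-dioxin-3-yl]-6-hydroxy-N-methoxy-N,3-dimethylhex-2-enamide | CON(C)C(=O)/C=C(\C)CC[C@H](O)[C@]1(C)C=C[C@@H](OO1)C(C)=O
F3 | step 13 | (2E,6S)-6-{(3S,6R)-6-[(2Z)-4-(1,3-dioxolan-2-yl)but-2-en-2-yl]-3-methyl-1,2-dioxan-3-yl}-6-hydroxy-N-methoxy-N,3-dimethylhex-2-enamide | CON(C)C(=O)/C=C(\C)CC[C@H](O)[C@]1(C)CC[C@@H](OO1)/C(C)=C\CC2OCCO2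
F4 | step 13 | (2E,6S)-6-{(3S,6R)-6-[(2Z)-4-(1,3-dioxolan-2-yl)but-2-en-2-yl]-3-methyl-1,2-dioxan-3-yl}-6-hydroxy-3-methylhex-2-enal | O=C/C=C(\C)CC[C@H](O)[C@]1(C)CC[C@@H](OO1)/C(C)=C\CC2OCCO2
F5 | step 13 | (1S,4E)-1-{(3S,6R)-6-[(2Z)-4-(1,3-dioxolan-2-yl)but-2-en-2-yl]-3-methyl-1,2-dioxan-3-yl}-4-methyl-6-oxohex-4-en-1-yl acetate | O=C/C=C(\C)CC[C@H](OC(C)=O)[C@]1(C)CC[C@@H](OO1)/C(C)=C\CC2OCCO2
F6 | step 13 | (1S,4E)-4-methyl-1-{(3S,6R)-3-methyl-6-[(2Z)-5-oxopent-2-en-2-yl]-1,2-dioxan-3-yl}-6-oxohex-4-en-1-yl acetate | O=C/C=C(\C)CC[C@H](OC(C)=O)[C@]1(C)CC[C@@H](OO1)/C(C)=C\CC=O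
F7 | step 13 | methyl (5Z)-6-{(3R,6S)-6-[(1S,4E)-1-acetoxy-4-methyl-6-oxohex-4-en-1-yl]-6-methyl-1,2-dioxan-3-yl}-3-hydroxy-2-methylidenehept-5-enoate (both C3 epimers) | O=C/C=C(\C)CC[C@H](OC(C)=O)[C@]1(C)CC[C@@H](OO1)/C(C)=C\CC(O)C(=C)C(=O)OC
F8 | step 14 | methyl (2E,5Z)-6-{(3R,6S)-6-[(1S,4E)-1-acetoxy-4-methyl-6-oxohex-4-en-1-yl]-6-methyl-1,2-dioxan-3-yl}-2-[(4,4,5,5-tetramethyl-1,3,2-dioxaborolan-2-yl)methyl]hepta-2,5-dienoate | O=C/C=C(\C)CC[C@H](OC(C)=O)[C@]1(C)CC[C@@H](OO1)/C(C)=C\C/C=C(/C(=O)OC)CB2OC(C)(C)C(C)(C)O2
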